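The target is read as two phthalide halves (C1–C11 and C1'–C11') joined through C6–C3' and C7–C7a'. Everything rests on the C3a'–C7a' bond, which is common to the cyclopentane (ring C), the bridging γ-lactone (ring D) and the second cyclohexene (ring E). It is made last, together with C4'–C5', by an intramolecular Diels–Alder reaction across a δ-lactone that already contains C6–C3' and C7–C7a': an (E)-allylidene diene on C7a' meets a vinyl group on C3' and sets both remaining stereocentres. The δ-lactone comes from (Z)-ligustilide and a chiral 2-pyranone by Diels–Alder reaction, ring-opening metathesis and elimination.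

Key step: step 9

Assumption: compounds 1, 3, 7 and 11 are taken as purchased (1 in enantiopure form); locants follow phthalide numbering of each half (C1 lactone carbonyl, O2, C3, C3a, C4–C7, C7a, C8–C11 side chain; primed for the second half).

Step 1
Reactants: 1 (S)-hex-1-yn-3-ol
Product: 2 (S)-tert-butyl(hex-1-yn-3-yloxy)dimethylsilane
Conditions: TBSCl, imidazole, DMF, 0 °C to rt
Reagents that add atoms: tert-butyldimethylsilyl chloride, CC(C)(C)[Si](C)(C)Cl
Why: O-silylation of a secondary propargylic alcohol leaves the stereocentre untouched and installs the bulky group that later shields one face of the pyranone.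

Step 2
Reactants: 2 (S)-tert-butyl(hex-1-yn-3-yloxy)dimethylsilane; 3 methyl (Z)-3-iodoprop-2-enoate
Product: 4 methyl (2Z,6S)-6-[(tert-butyldimethylsilyl)oxy]non-2-en-4-ynoate
Conditions: Pd(PPh3)2Cl2 (2 mol %), CuI (4 mol %), Et3N, THF, rt
Reagents that add atoms: none
Why: Sonogashira coupling of a terminal alkyne with a (Z)-β-iodoacrylate should proceed at room temperature with retention of the Z geometry.

Step 3
Reactants: 4 methyl (2Z,6S)-6-[(tert-butyldimethylsilyl)oxy]non-2-en-4-ynoate
Product: 6 6-[(1S)-1-[(tert-butyldimethylsilyl)oxy]butyl]-2H-pyran-2-one, via enynoic acid 5 (not isolated)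
Conditions: LiOH, THF/H2O, 0 °C; 1 M HCl work-up; then ZnBr2 (10 mol %), THF, rt
Reagents that add atoms: lithium hydroxide, [Li+].[OH-]
Why: Saponification followed by ZnBr2-catalysed 6-endo-dig lactonisation of the (Z)-2-en-4-ynoic acid should give the 6-substituted 2-pyranone, the carboxylate attacking the alkyne carbon remote from the acid.

Step 4
Reactants: 6 6-[(1S)-1-[(tert-butyldimethylsilyl)oxy]butyl]-2H-pyran-2-one; 7 (Z)-ligustilide
Product: 8 endo Diels–Alder adduct: a 2-oxabicyclo[2.2.2]oct-5-en-3-one annulated on C6–C7 of the ligustilide half; bridgehead C3' (oxygen-bearing, carrying the (S)-1-silyloxybutyl chain) bonded to C6, bridgehead C7a' (CH) bonded to C7; H-6 and H-7 cis and syn to the lactone bridge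
Conditions: 6 (3 equiv), BHT, CH2Cl2, 1.2 GPa, 25 °C; excess 6 recovered
Reagents that add atoms: none
Why: This is a high-pressure inverse-electron-demand Diels–Alder reaction of a 2-pyranone with the C6=C7 bond of ligustilide (its dienophilic site), run cold so that CO2 is retained; the nucleophilic C6 should bond to the electrophilic pyranone C6, the endo mode puts the butenolide under the diene, and attack anti to the silyloxy group of the (S)-carbinol (C–H eclipsing the ring double bond to avoid allylic strain) should set C6, C7, C7a' and C3' in the absolute sense, the other facial isomer being a separable diastereomer.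

Step 5
Reactants: 8 endo Diels–Alder adduct (silyl ether)
Product: 9 the corresponding (S)-1-hydroxybutyl adduct (secondary alcohol on the chain at C3'; ring stereocentres as in 8)
Conditions: HF·pyridine, THF, 0 °C to rt
Reagents that add atoms: none
Why: Fluoride desilylation under mildly acidic conditions should cleave the hindered secondary silyl ether without touching the lactones or the enol ester.

Step 6
Reactants: 9 (S)-1-hydroxybutyl adduct
Product: 10 butanoyl adduct (ketone at C8'; bicyclic lactone with etheno bridge C7'=C3a'; ring stereocentres as in 8)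
Conditions: Dess–Martin periodinane, pyridine, CH2Cl2, rt
Reagents that add atoms: none
Why: Dess–Martin oxidation of the secondary alcohol gives the butanoyl ketone under neutral conditions and erases the auxiliary stereocentre once it has done its work.

Step 7
Reactants: 10 butanoyl adduct; 11 (Z)-but-2-ene-1,4-diyl diacetate
Product: 13 cis-fused δ-lactone carrying at C7a' (H) an (E)-3-acetoxyprop-1-enyl group and at C3' a vinyl group and the butanoyl group; both alkenyl groups trans to H-6 and H-7, via divinyl lactone 12 (not isolated)
Conditions: ethylene (1 atm), second-generation Grubbs catalyst RuCl2(=CHPh)(H2IMes)(PCy3) (5 mol %), CH2Cl2, 40 °C; argon purge; then 11 (5 equiv), second-generation Hoveyda–Grubbs catalyst RuCl2(=CH-C6H4-2-OiPr)(H2IMes) (5 mol %), 1,4-benzoquinone (10 mol %), 40 °C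
Reagents that add atoms: ethylene, C=C
Why: Ring-opening metathesis of the strained bicyclooctene with ethylene should release two cis vinyl groups; cross-metathesis should then engage only the vinyl group on the tertiary C7a', because the one on quaternary C3' is too hindered and the tri- and tetrasubstituted alkenes of the ligustilide half are inert to the ruthenium carbene.

Step 8
Reactants: 13 allylic acetate
Product: 14 cis-fused δ-lactone with an (E)-prop-2-en-1-ylidene group on C7a' (vinyl cis to C7, anti to the lactone C=O) and vinyl (trans to H-6) plus butanoyl on C3'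
Conditions: DBU, CH2Cl2, 0 °C to rt
Reagents that add atoms: none
Why: In this vinylogous E1cB (1,4-) elimination, DBU removes the acidic C7a'–H (α to the lactone and allylic) and the extended dienolate expels acetate, which should give the conjugated diene with the E geometry.

Step 9
Reactants: 14 (E)-allylidene vinyl δ-lactone
Product: 15 CNP0423313.1 (target)
Conditions: toluene (5 mM), BHT, 110 °C, sealed tube
Reagents that add atoms: none
Why: A thermal, concerted [4+2] cycloaddition joins the electron-poor dienoate C7a'=C7'–C6'=C5' to the vinyl group C3a'=C4', forming C3a'–C7a' and C4'–C5'. The closest known reaction type is the type 1 intramolecular Diels–Alder reaction of 1,3,8-nonatrienes to hydrindenes, here with two three-atom tethers (C7–C6–C3' and C1'–O2'–C3') that are the two halves of the δ-lactone. The new C3a'–C7a' bond closes ring C (C6, C7, C7a', C3a', C3') and ring D (C1', O2', C3', C3a', C7a') as five-membered rings in the fused mode across the 1,4-positions of the δ-lactone, and ring E is the cyclohexene of the cycloaddition itself. C7a' is controlled by the tether, since the vinyl group is fixed on the lactone face cis to C5 and C7a and can reach only that face of the diene terminus; C3a' is controlled by the E geometry of C7a'=C7', which holds C6' and C5' on the side of C7, so that C4' ends there and H-3a' ends syn to the lactone bridge. The step needs the fused rather than the bridged mode and must be faster than a [1,5]-hydrogen shift from C7–H into the diene; the three-atom tethers allow only the fused mode, and the enforced proximity of C3a' and C7a' across the ring should keep the barrier low.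

Compound list
1 | (S)-hex-1-yn-3-ol | CCC[C@H](O)C#C | starting material
2 | (S)-tert-butyl(hex-1-yn-3-yloxy)dimethylsilane | CCC[C@H](O[Si](C)(C)C(C)(C)C)C#C | intermediate
3 | methyl (Z)-3-iodoprop-2-enoate | COC(=O)/C=C\I | starting material
4 | methyl (2Z,6S)-6-[(tert-butyldimethylsilyl)oxy]non-2-en-4-ynoate | CCC[C@H](O[Si](C)(C)C(C)(C)C)C#C/C=C\C(=O)OC | intermediate
5 | (2Z,6S)-6-[(tert-butyldimethylsilyl)oxy]non-2-en-4-ynoic acid (not isolated) | CCC[C@H](O[Si](C)(C)C(C)(C)C)C#C/C=C\C(=O)O | intermediate
6 | 6-[(1S)-1-[(tert-butyldimethylsilyl)oxy]butyl]-2H-pyran-2-one | CCC[C@H](O[Si](C)(C)C(C)(C)C)C1=CC=CC(=O)O1 | intermediate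
7 | (Z)-ligustilide, (3Z)-3-butylidene-4,5-dihydro-2-benzofuran-1(3H)-one | CCC/C=C1\OC(=O)C2=C1CCC=C2 | starting material
8 | endo pyranone–ligustilide Diels–Alder adduct, silyl ether | CCC/C=C1\OC(=O)C2=C1CC[C@@H]3[C@H]2[C@@H]4C=C[C@]3(OC4=O)[C@@H](O[Si](C)(C)C(C)(C)C)CCC | intermediate
9 | endo adduct, (S)-1-hydroxybutyl at C3' | CCC/C=C1\OC(=O)C2=C1CC[C@@H]3[C@H]2[C@@H]4C=C[C@]3(OC4=O)[C@@H](O)CCC | intermediate
10 | endo adduct, butanoyl at C3' | CCC/C=C1\OC(=O)C2=C1CC[C@@H]3[C@H]2[C@@H]4C=C[C@]3(OC4=O)C(=O)CCC | intermediate
11 | (Z)-but-2-ene-1,4-diyl diacetate | CC(=O)OC/C=C\COC(C)=O | starting material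
12 | cis-divinyl δ-lactone (vinyl on C7a' and on C3', both trans to H-6/H-7; not isolated) | CCC/C=C1\OC(=O)C2=C1CC[C@@H]3[C@H]2[C@H](C=C)C(=O)O[C@@]3(C=C)C(=O)CCC | intermediate
13 | δ-lactone with (E)-3-acetoxyprop-1-enyl on C7a' and vinyl on C3' | CCC/C=C1\OC(=O)C2=C1CC[C@@H]3[C@H]2[C@H](/C=C/COC(C)=O)C(=O)O[C@@]3(C=C)C(=O)CCC | intermediate
14 | δ-lactone with (E)-prop-2-en-1-ylidene on C7a' and vinyl on C3' | CCC/C=C1\OC(=O)C2=C1CC[C@@H]3[C@H]2/C(=C\C=C)C(=O)O[C@@]3(C=C)C(=O)CCC | intermediate
15 | CNP0423313.1 | CCC/C=C1\OC(=O)C2=C1CC[C@@H]1[C@H]2[C@]23C=CCC[C@@H]2[C@@]1(C(=O)CCC)OC3=O | target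

Total step count: 9. Longest linear sequence: 9 (steps 1 to 9; 3, 7 and 11 enter as purchased partners).

Steps most likely to fail

Step 9. The cycloaddition may be outrun by a sigmatropic [1,5]-hydrogen shift from C7–H into the diene, or by oligomerisation, before the strained bicyclo[2.2.1] transition state is reached. The fallback sets out from 14 and returns directly to 15. It replaces the thermal pericyclic mode by a metal-templated stepwise [4+2] of the unactivated diene-ene through a rhodacycle at 25 to 40 °C ([Rh(cod)Cl]2, AgSbF6, CH2Cl2/hexafluoroisopropanol), a temperature at which the hydrogen shift is frozen. It makes no new compound (F0).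

Step 4. The 6-alkylpyranone may react too slowly, ligustilide may dimerise instead, or the facial selectivity may be poor. The fallback sets out from 6 and returns to 8. Bromination (Br2, CH2Cl2, then Et3N) gives the 3-bromopyranone F1, an ambiphilic and more reactive diene that keeps the same regiochemistry. Its cycloaddition with 7 (toluene, 80 °C, or 1.2 GPa at rt) gives the bromo adduct F2, with bromine on bridgehead C7a'. Radical debromination (Bu3SnH, Et3B, air, toluene, 0 °C) then gives 8.

Step 7. Ring opening of the hindered bicyclooctene may stall, the vinyl group on C7a' may migrate into conjugation, or cross-metathesis may occur at the wrong vinyl group. The fallback avoids metathesis; it sets out from 10 and returns to 14, bypassing 13 and step 8. OsO4 (cat.) with N-methylmorpholine N-oxide in acetone/H2O dihydroxylates the strained bridge alkene from the lactone side to the diol F3. NaIO4 (THF/H2O) cleaves it to the dialdehyde F4. Ph3P=CH2 (2 equiv, THF, −78 °C) methylenates only the non-enolisable aldehyde on C3', the other being masked as its enolate, to give the hydroxymethylene lactone F5. Triflation under non-chelating conditions (Tf2O, aqueous Me4NOH, toluene) gives the enol triflate F6 with the triflate anti to the lactone carbonyl. Stille coupling with tributyl(vinyl)stannane (Pd(PPh3)4, LiCl, THF, rt) then gives 14 with retention of geometry.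

Further compounds
F0 | step 9 | none | none
F1 | step 4 | 3-bromo-6-[(1S)-1-[(tert-butyldimethylsilyl)oxy]butyl]-2H-pyran-2-one | CCC[C@H](O[Si](C)(C)C(C)(C)C)C1=CC=C(Br)C(=O)O1
F2 | step 4 | endo adduct with bromine on bridgehead C7a', silyl ether | CCC/C=C1\OC(=O)C2=C1CC[C@@H]3[C@H]2[C@]4(Br)C=C[C@]3(OC4=O)[C@@H](O[Si](C)(C)C(C)(C)C)CCC
F3 | step 7 | cis-diol of 10 at C7' and C3a', hydroxyls syn to the lactone bridge | CCC/C=C1\OC(=O)C2=C1CC[C@@H]3[C@H]2[C@@H]4[C@@H](O)[C@@H](O)[C@]3(OC4=O)C(=O)CCC
F4 | step 7 | δ-lactone dialdehyde (formyl on C7a' and on C3') | CCC/C=C1\OC(=O)C2=C1CC[C@@H]3[C@H]2[C@H](C=O)C(=O)O[C@@]3(C=O)C(=O)CCC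
F5 | step 7 | δ-lactone with hydroxymethylene on C7a' and vinyl on C3' | CCC/C=C1\OC(=O)C2=C1CC[C@@H]3[C@H]2/C(=C/O)C(=O)O[C@@]3(C=C)C(=O)CCC
F6 | step 7 | enol triflate of F5, triflate anti to the lactone carbonyl | CCC/C=C1\OC(=O)C2=C1CC[C@@H]3[C@H]2/C(=C\OS(=O)(=O)C(F)(F)F)C(=O)O[C@@]3(C=C)C(=O)CCC
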